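**Assumption:** the benzyl‑protected building blocks 1, 6 and 8 are taken as catalogue chemicals; all selectivities are estimates and nothing here has been run.

**Abbreviations:** ECG = (−)‑epicatechin 3‑O‑gallate skeleton (2R, 2‑aryl and 3‑O‑galloyl both α). "Hepta‑O‑benzyl" = benzyl ethers on O5, O7, O3′, O4′ and the three galloyl phenols. The target is ECG‑(4β→8)‑ECG‑(4β→6)‑(+)‑catechin.

## Retrosynthetic overview

1. Target 20 ⇐ global hydrogenolysis (18 OBn, 3 C–Br) of the protected trimer 19.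
2. 19 ⇐ Ag(I)‑promoted 4β→6 coupling of dimeric C4‑thioether 15 with 8‑bromo‑tetra‑O‑benzyl‑(+)‑catechin 18 (C8 blocked; terminal C‑ring comes from the chiral pool).
3. 15 ⇐ one flask: the C‑rings of the middle and then the top unit are closed by C4–C4a Friedel–Crafts cyclisation of the acyclic acetals 9 and 10; the C4 cations are trapped in situ (thiol, then C8 of the middle unit) to give the 4β→8 bond.
4. 9 and 10 ⇐ threo aryl ether 7 (cis‑epoxide 5 + phenol 6, SN2 inversion), then galloylation and, for 10, dibromination.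
5. 5 ⇐ Jacobsen epoxidation of Z‑alkene 4 ⇐ Sonogashira/Lindlar from 1 and 2. All aromatic rings are purchased.

## Route

**Step 1**
Reactants: 1 4‑bromo‑1,2‑bis(benzyloxy)benzene; 2 3,3‑diethoxyprop‑1‑yne
Product: 3 1,2‑bis(benzyloxy)‑4‑(3,3‑diethoxyprop‑1‑yn‑1‑yl)benzene
Conditions: Pd(PPh3)2Cl2 (3 mol%), CuI (5 mol%), Et3N, 70 °C
Reagents that add atoms: none
Why: Sonogashira coupling of an aryl bromide with a terminal alkyne installs the three‑carbon chain with C4 already at the aldehyde oxidation level (as the acetal).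

**Step 2**
Reactants: 3 1,2‑bis(benzyloxy)‑4‑(3,3‑diethoxyprop‑1‑yn‑1‑yl)benzene
Product: 4 (Z)‑1,2‑bis(benzyloxy)‑4‑(3,3‑diethoxyprop‑1‑en‑1‑yl)benzene
Conditions: H2 (1 atm), Lindlar catalyst, quinoline, EtOAc, rt
Reagents that add atoms: none
Why: Lindlar semihydrogenation adds H2 syn to give the Z‑alkene without cleaving benzyl ethers or the acetal.

**Step 3**
Reactants: 4 (Z)‑1,2‑bis(benzyloxy)‑4‑(3,3‑diethoxyprop‑1‑en‑1‑yl)benzene
Product: 5 (2S,3S)‑2‑[3,4‑bis(benzyloxy)phenyl]‑3‑(diethoxymethyl)oxirane (cis)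
Conditions: (S,S)‑Jacobsen Mn(salen)Cl (5 mol%), NaOCl aq (pH 11.3), 4‑phenylpyridine N‑oxide, CH2Cl2, 0 °C
Reagents that add atoms: sodium hypochlorite, [Na+].[O-]Cl
Why: Jacobsen–Katsuki epoxidation of a cis‑β‑substituted styrene sets both C–O stereocentres as the cis (2S,3S) epoxide, the (S,S) catalyst being chosen by analogy with cis‑cinnamates and cis‑β‑methylstyrene, and the basic medium protects the electron‑rich epoxide and the acetal.

**Step 4**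
Reactants: 5 (2S,3S)‑2‑[3,4‑bis(benzyloxy)phenyl]‑3‑(diethoxymethyl)oxirane; 6 3,5‑bis(benzyloxy)phenol
Product: 7 (1R,2S)‑1‑[3,4‑bis(benzyloxy)phenyl]‑1‑[3,5‑bis(benzyloxy)phenoxy]‑3,3‑diethoxypropan‑2‑ol
Conditions: 6 (1.3 equiv), Cs2CO3 (0.3 equiv), DMF, 80 °C
Reagents that add atoms: none
Why: Base‑mediated SN2 epoxide opening by phenoxide at the benzylic carbon (the carbon next to the acetal is deactivated) proceeds with inversion, so the cis‑epoxide gives the threo aryl ether, which is the 2,3‑cis (epicatechin) relationship with future C2 = R and the untouched carbinol as future C3.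

**Step 5**
Reactants: 7 (1R,2S)‑1‑[3,4‑bis(benzyloxy)phenyl]‑1‑[3,5‑bis(benzyloxy)phenoxy]‑3,3‑diethoxypropan‑2‑ol; 8 3,4,5‑tris(benzyloxy)benzoic acid
Product: 9 (1R,2S)‑1‑[3,4‑bis(benzyloxy)phenyl]‑1‑[3,5‑bis(benzyloxy)phenoxy]‑3,3‑diethoxypropan‑2‑yl 3,4,5‑tris(benzyloxy)benzoate
Conditions: 8 (1.5 equiv), EDC·HCl, DMAP, CH2Cl2, rt
Reagents that add atoms: none
Why: Steglich esterification acylates the only free hydroxyl with retention, putting the gallate in place before any ring exists.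

**Step 6**
Reactants: 9 (1R,2S)‑1‑[3,4‑bis(benzyloxy)phenyl]‑1‑[3,5‑bis(benzyloxy)phenoxy]‑3,3‑diethoxypropan‑2‑yl 3,4,5‑tris(benzyloxy)benzoate
Product: 10 (1R,2S)‑1‑[3,4‑bis(benzyloxy)phenyl]‑1‑[2,4‑dibromo‑3,5‑bis(benzyloxy)phenoxy]‑3,3‑diethoxypropan‑2‑yl 3,4,5‑tris(benzyloxy)benzoate
Conditions: NBS (2.05 equiv), CH2Cl2, −40 → 0 °C, dark
Reagents that add atoms: N‑bromosuccinimide, O=C1CCC(=O)N1Br
Why: Electrophilic aromatic bromination is fastest on the trioxygenated ring, first at the position between the two OBn groups and then at one position ortho to the bulky ether, leaving one ortho carbon free for ring closure and placing bromine on the future C6 and C8 of the top unit.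

**Step 7**
Reactants: 9 (1R,2S)‑1‑[3,4‑bis(benzyloxy)phenyl]‑1‑[3,5‑bis(benzyloxy)phenoxy]‑3,3‑diethoxypropan‑2‑yl 3,4,5‑tris(benzyloxy)benzoate; 11 2,6‑dimethylbenzenethiol; 10 (1R,2S)‑1‑[3,4‑bis(benzyloxy)phenyl]‑1‑[2,4‑dibromo‑3,5‑bis(benzyloxy)phenoxy]‑3,3‑diethoxypropan‑2‑yl 3,4,5‑tris(benzyloxy)benzoate
Product: 15 protected dimer thioether [6,8‑dibromo‑hepta‑O‑benzyl‑ECG]‑(4β→8)‑[4β‑(2,6‑dimethylphenylthio)‑hepta‑O‑benzyl‑ECG], via 4β‑ethoxyflavan gallate 12 (not isolated), via 4β‑arylthioflavan gallate 13 (not isolated), via 6,8‑dibromo‑4β‑ethoxyflavan gallate 14 (not isolated)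
Conditions: 9 (1.2 equiv), 11 (1.2 equiv), TMSOTf (0.3 equiv), 5 Å MS, CH2Cl2, −40 °C, 1 h; then 10 (1.0 equiv) dropwise, −40 → −20 °C
Reagents that add atoms: none
Why: Proposed new method: acid ionises each acetal to an oxocarbenium ion (assisted by the neighbouring galloyl carbonyl) that the free ortho carbon of the dialkoxyphenyl ether captures in a six‑ring Friedel–Crafts closure, the resulting 4‑ethoxyflavan re‑ionises to the A‑ring‑stabilised C4 cation, and this is attacked anti to the 3‑O‑galloyl group (4β) by thiol 11 for the middle unit and by C8 of 13 for the top unit, the soft C4–S bond of 13 being inert to the hard acid and the bromines of 14 preventing oligomerisation; the closest known chemistry is acid cyclisation of 3‑aryloxypropanal acetals to 4‑alkoxychromans combined with Lewis‑acid interflavan coupling using orthogonal C4–O/C4–S leaving groups and C8‑bromo capping.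

**Step 8**
Reactants: 16 (+)‑catechin
Product: 17 (2R,3S)‑5,7‑bis(benzyloxy)‑2‑[3,4‑bis(benzyloxy)phenyl]chroman‑3‑ol (5,7,3′,4′‑tetra‑O‑benzyl‑(+)‑catechin)
Conditions: BnBr (4.4 equiv), K2CO3, DMF, 0 °C → rt
Reagents that add atoms: benzyl bromide, BrCc1ccccc1
Why: Williamson etherification with carbonate base alkylates the four phenols and leaves the less acidic secondary 3‑OH free.

**Step 9**
Reactants: 17 5,7,3′,4′‑tetra‑O‑benzyl‑(+)‑catechin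
Product: 18 (2R,3S)‑5,7‑bis(benzyloxy)‑2‑[3,4‑bis(benzyloxy)phenyl]‑8‑bromochroman‑3‑ol
Conditions: NBS (1.0 equiv), CH2Cl2, −78 → 0 °C
Reagents that add atoms: N‑bromosuccinimide, O=C1CCC(=O)N1Br
Why: Electrophilic aromatic bromination of benzylated flavan‑3‑ols occurs at the more accessible C8, which blocks that carbon so that only C6 can act as nucleophile.

**Step 10**
Reactants: 15 protected dimer thioether; 18 (2R,3S)‑5,7‑bis(benzyloxy)‑2‑[3,4‑bis(benzyloxy)phenyl]‑8‑bromochroman‑3‑ol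
Product: 19 protected trimer [6,8‑dibromo‑hepta‑O‑benzyl‑ECG]‑(4β→8)‑[hepta‑O‑benzyl‑ECG]‑(4β→6)‑[8‑bromo‑5,7,3′,4′‑tetra‑O‑benzyl‑(+)‑catechin]
Conditions: 18 (3 equiv), AgBF4 (2 equiv), 2,6‑di‑tert‑butyl‑4‑methylpyridine (1.5 equiv), 4 Å MS, CH2Cl2/THF, −40 → 0 °C
Reagents that add atoms: none
Why: Thiophilic Ag(I) activation of the C4–S bond gives the flavan‑4‑yl cation of the middle unit, and Friedel–Crafts attack by the only free A‑ring carbon of 18 (C6) anti to the 3‑O‑galloyl group of the 2,3‑cis unit sets the 4β→6 bond, with every other nucleophilic A‑ring carbon substituted or bromine‑capped.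

**Step 11**
Reactants: 19 protected trimer
Product: 20 epicatechin‑3‑O‑gallate‑(4β→8)‑epicatechin‑3‑O‑gallate‑(4β→6)‑catechin (target)
Conditions: H2 (1 atm), 20% Pd(OH)2/C, Et3N (3.5 equiv), THF/MeOH/H2O, rt; Sephadex LH‑20
Reagents that add atoms: none
Why: Catalytic hydrogenolysis removes all 18 benzyl ethers and the three aryl bromides in one operation, leaving gallate esters, interflavan bonds and all stereocentres untouched.

## Compound list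

1 | 4‑bromo‑1,2‑bis(benzyloxy)benzene | Brc1ccc(OCc2ccccc2)c(OCc2ccccc2)c1 | starting material
2 | 3,3‑diethoxyprop‑1‑yne | C#CC(OCC)OCC | starting material
3 | 1,2‑bis(benzyloxy)‑4‑(3,3‑diethoxyprop‑1‑yn‑1‑yl)benzene | CCOC(OCC)C#Cc1ccc(OCc2ccccc2)c(OCc2ccccc2)c1 | intermediate
4 | (Z)‑1,2‑bis(benzyloxy)‑4‑(3,3‑diethoxyprop‑1‑en‑1‑yl)benzene | CCOC(OCC)/C=C\c1ccc(OCc2ccccc2)c(OCc2ccccc2)c1 | intermediate
5 | (2S,3S)‑2‑[3,4‑bis(benzyloxy)phenyl]‑3‑(diethoxymethyl)oxirane (cis) | O1[C@@H](c2ccc(OCc3ccccc3)c(OCc3ccccc3)c2)[C@H]1C(OCC)OCC | intermediate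
6 | 3,5‑bis(benzyloxy)phenol | Oc1cc(OCc2ccccc2)cc(OCc2ccccc2)c1 | starting material
7 | (1R,2S)‑1‑[3,4‑bis(benzyloxy)phenyl]‑1‑[3,5‑bis(benzyloxy)phenoxy]‑3,3‑diethoxypropan‑2‑ol | O([C@H](c1ccc(OCc2ccccc2)c(OCc2ccccc2)c1)[C@H](O)C(OCC)OCC)c1cc(OCc2ccccc2)cc(OCc2ccccc2)c1 | intermediate
8 | 3,4,5‑tris(benzyloxy)benzoic acid | OC(=O)c1cc(OCc2ccccc2)c(OCc2ccccc2)c(OCc2ccccc2)c1 | starting material
9 | (1R,2S)‑1‑[3,4‑bis(benzyloxy)phenyl]‑1‑[3,5‑bis(benzyloxy)phenoxy]‑3,3‑diethoxypropan‑2‑yl 3,4,5‑tris(benzyloxy)benzoate | O([C@H](c1ccc(OCc2ccccc2)c(OCc2ccccc2)c1)[C@H](OC(=O)c1cc(OCc2ccccc2)c(OCc2ccccc2)c(OCc2ccccc2)c1)C(OCC)OCC)c1cc(OCc2ccccc2)cc(OCc2ccccc2)c1 | intermediate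
10 | (1R,2S)‑1‑[3,4‑bis(benzyloxy)phenyl]‑1‑[2,4‑dibromo‑3,5‑bis(benzyloxy)phenoxy]‑3,3‑diethoxypropan‑2‑yl 3,4,5‑tris(benzyloxy)benzoate | O([C@H](c1ccc(OCc2ccccc2)c(OCc2ccccc2)c1)[C@H](OC(=O)c1cc(OCc2ccccc2)c(OCc2ccccc2)c(OCc2ccccc2)c1)C(OCC)OCC)c1c(Br)c(OCc2ccccc2)c(Br)c(OCc2ccccc2)c1 | intermediate
11 | 2,6‑dimethylbenzenethiol | Cc1cccc(C)c1S | starting material
12 | (2R,3R,4S)‑5,7‑bis(benzyloxy)‑2‑[3,4‑bis(benzyloxy)phenyl]‑4‑ethoxychroman‑3‑yl 3,4,5‑tris(benzyloxy)benzoate (2,3‑cis, 4β‑OEt) | c1c(OCc2ccccc2)cc(OCc2ccccc2)c2c1O[C@H](c1ccc(OCc3ccccc3)c(OCc3ccccc3)c1)[C@H](OC(=O)c1cc(OCc3ccccc3)c(OCc3ccccc3)c(OCc3ccccc3)c1)[C@H]2OCC | intermediate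
13 | (2R,3S,4S)‑5,7‑bis(benzyloxy)‑2‑[3,4‑bis(benzyloxy)phenyl]‑4‑[(2,6‑dimethylphenyl)sulfanyl]chroman‑3‑yl 3,4,5‑tris(benzyloxy)benzoate (ECG skeleton, 4β‑S) | c1c(OCc2ccccc2)cc(OCc2ccccc2)c2c1O[C@H](c1ccc(OCc3ccccc3)c(OCc3ccccc3)c1)[C@H](OC(=O)c1cc(OCc3ccccc3)c(OCc3ccccc3)c(OCc3ccccc3)c1)[C@H]2Sc1c(C)cccc1C | intermediate
14 | (2R,3R,4S)‑6,8‑dibromo‑5,7‑bis(benzyloxy)‑2‑[3,4‑bis(benzyloxy)phenyl]‑4‑ethoxychroman‑3‑yl 3,4,5‑tris(benzyloxy)benzoate (4β‑OEt) | Brc1c(OCc2ccccc2)c(Br)c(OCc2ccccc2)c2c1O[C@H](c1ccc(OCc3ccccc3)c(OCc3ccccc3)c1)[C@H](OC(=O)c1cc(OCc3ccccc3)c(OCc3ccccc3)c(OCc3ccccc3)c1)[C@H]2OCC | intermediate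
15 | [6,8‑dibromo‑hepta‑O‑benzyl‑ECG]‑(4β→8)‑[4β‑(2,6‑dimethylphenylthio)‑hepta‑O‑benzyl‑ECG] | O=C(O[C@@H]1[C@@H](c2c(OCc4ccccc4)cc(OCc4ccccc4)c3c2O[C@H](c2ccc(OCc4ccccc4)c(OCc4ccccc4)c2)[C@H](OC(=O)c2cc(OCc4ccccc4)c(OCc4ccccc4)c(OCc4ccccc4)c2)[C@H]3Sc2c(C)cccc2C)c2c(OCc3ccccc3)c(Br)c(OCc3ccccc3)c(Br)c2O[C@@H]1c1ccc(OCc2ccccc2)c(OCc2ccccc2)c1)c1cc(OCc2ccccc2)c(OCc2ccccc2)c(OCc2ccccc2)c1 | intermediate
16 | (+)‑catechin, (2R,3S) | O[C@H]1Cc2c(O)cc(O)cc2O[C@@H]1c1ccc(O)c(O)c1 | starting material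
17 | 5,7,3′,4′‑tetra‑O‑benzyl‑(+)‑catechin | O[C@H]1Cc2c(OCc3ccccc3)cc(OCc3ccccc3)cc2O[C@@H]1c1ccc(OCc2ccccc2)c(OCc2ccccc2)c1 | intermediate
18 | 8‑bromo‑5,7,3′,4′‑tetra‑O‑benzyl‑(+)‑catechin | O[C@H]1Cc2c(OCc3ccccc3)cc(OCc3ccccc3)c(Br)c2O[C@@H]1c1ccc(OCc2ccccc2)c(OCc2ccccc2)c1 | intermediate
19 | [6,8‑dibromo‑hepta‑O‑benzyl‑ECG]‑(4β→8)‑[hepta‑O‑benzyl‑ECG]‑(4β→6)‑[8‑bromo‑5,7,3′,4′‑tetra‑O‑benzyl‑(+)‑catechin] | O=C(O[C@@H]1[C@@H](c2c(OCc4ccccc4)cc(OCc4ccccc4)c3c2O[C@H](c2ccc(OCc4ccccc4)c(OCc4ccccc4)c2)[C@H](OC(=O)c2cc(OCc4ccccc4)c(OCc4ccccc4)c(OCc4ccccc4)c2)[C@H]3c2c(OCc4ccccc4)c(Br)c3c(c2OCc5ccccc5)C[C@H](O)[C@@H](c2ccc(OCc4ccccc4)c(OCc4ccccc4)c2)O3)c2c(OCc3ccccc3)c(Br)c(OCc3ccccc3)c(Br)c2O[C@@H]1c1ccc(OCc2ccccc2)c(OCc2ccccc2)c1)c1cc(OCc2ccccc2)c(OCc2ccccc2)c(OCc2ccccc2)c1 | intermediate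
20 | epicatechin‑3‑O‑gallate‑(4β→8)‑epicatechin‑3‑O‑gallate‑(4β→6)‑catechin (CNP0154615.1) | O=C(O[C@@H]1[C@@H](c2c(O)cc(O)c3c2O[C@H](c2ccc(O)c(O)c2)[C@H](OC(=O)c2cc(O)c(O)c(O)c2)[C@H]3c2c(O)cc3c(c2O)C[C@H](O)[C@@H](c2ccc(O)c(O)c2)O3)c2c(O)cc(O)cc2O[C@@H]1c1ccc(O)c(O)c1)c1cc(O)c(O)c(O)c1 | target

## Totals and risk

Total steps: 11. Longest linear sequence: 9 (steps 1–7, 10, 11).

**Most likely to fail, 1: step 7 (one‑pot double cyclisation and coupling).** The dibrominated ring of 10 is a weak nucleophile, so three side paths are possible: capture of its oxocarbenium ion by 13 before ring closure (which would set top C4 without control), five‑ring closure onto the B‑ring, or loss of the C4–S bond of 13. The fallback sets out from 9 and returns at 15. It closes the rings one at a time on the unbrominated, more nucleophilic arene and installs the bromine caps only afterwards, so 10 is no longer used. 9 is cyclised with catalytic camphorsulfonic acid in EtOH/CH2Cl2 at 0 °C and the 4β‑ethoxyflavan gallate 12 is isolated. 12 is dibrominated with NBS (2 equiv) to the 6,8‑dibromo‑4β‑ethoxyflavan gallate 14. A second portion of 9 is cyclised with 11 and TMSOTf and the thioether 13 is isolated. 14 and 13 are then joined with BF3·OEt2 at −78 °C to give 15. It makes no compound that the list does not hold (none F0).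

**Most likely to fail, 2: step 10 (4β→6 coupling).** C6 of 18 is flanked by two benzyloxy groups and deactivated by the C8 bromine, so the dimer cation may eliminate or decompose before it is captured. The fallback sets out from 18 and 15 and returns at 20. 18 is debenzylated with BCl3/pentamethylbenzene at −78 °C (aryl bromide retained) to 8‑bromo‑(+)‑catechin F4. The free phloroglucinol‑type ring of F4, still blocked at C8, is a much stronger and less hindered C6 nucleophile. F4 (excess) is coupled with 15 using AgBF4 in THF to give [6,8‑dibromo‑hepta‑O‑benzyl‑ECG]‑(4β→8)‑[hepta‑O‑benzyl‑ECG]‑(4β→6)‑[8‑bromo‑(+)‑catechin] F5. Hydrogenolysis of F5 under the step 11 conditions gives 20.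

**Most likely to fail, 3: step 3 (asymmetric cis‑epoxidation).** The electron‑rich styrene may give cis/trans leakage or insufficient ee. The fallback sets out from 4 and returns at 9, setting the stereocentres through a trans‑epoxide and two inversions. 4 is isomerised with catalytic (PhS)2 under light to (E)‑1,2‑bis(benzyloxy)‑4‑(3,3‑diethoxyprop‑1‑en‑1‑yl)benzene F1. Shi epoxidation with the enantiomeric (L‑fructose‑derived) ketone and Oxone at pH 10.5 gives (2R,3S)‑2‑(diethoxymethyl)‑3‑[3,4‑bis(benzyloxy)phenyl]oxirane F2. Phenoxide opening with 6 as in step 4 (inversion at the benzylic carbon) gives the erythro alcohol (1R,2R)‑1‑[3,4‑bis(benzyloxy)phenyl]‑1‑[3,5‑bis(benzyloxy)phenoxy]‑3,3‑diethoxypropan‑2‑ol F3. Mitsunobu esterification of F3 with 8 (PPh3, DIAD, toluene) inverts the carbinol and installs the gallate in the same step, giving 9; this Mitsunobu is slow next to the acetal and is the weak point of the fallback.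

## Further compounds

F1 | step 3 | (E)‑1,2‑bis(benzyloxy)‑4‑(3,3‑diethoxyprop‑1‑en‑1‑yl)benzene | CCOC(OCC)/C=C/c1ccc(OCc2ccccc2)c(OCc2ccccc2)c1
F2 | step 3 | (2R,3S)‑2‑(diethoxymethyl)‑3‑[3,4‑bis(benzyloxy)phenyl]oxirane (trans) | O1[C@@H](c2ccc(OCc3ccccc3)c(OCc3ccccc3)c2)[C@@H]1C(OCC)OCC
F3 | step 3 | (1R,2R)‑1‑[3,4‑bis(benzyloxy)phenyl]‑1‑[3,5‑bis(benzyloxy)phenoxy]‑3,3‑diethoxypropan‑2‑ol | O([C@H](c1ccc(OCc2ccccc2)c(OCc2ccccc2)c1)[C@@H](O)C(OCC)OCC)c1cc(OCc2ccccc2)cc(OCc2ccccc2)c1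
F0 | step 7 | none | none
F4 | step 10 | 8‑bromo‑(+)‑catechin | O[C@H]1Cc2c(O)cc(O)c(Br)c2O[C@@H]1c1ccc(O)c(O)c1
F5 | step 10 | [6,8‑dibromo‑hepta‑O‑benzyl‑ECG]‑(4β→8)‑[hepta‑O‑benzyl‑ECG]‑(4β→6)‑[8‑bromo‑(+)‑catechin] | O=C(O[C@@H]1[C@@H](c2c(OCc4ccccc4)cc(OCc4ccccc4)c3c2O[C@H](c2ccc(OCc4ccccc4)c(OCc4ccccc4)c2)[C@H](OC(=O)c2cc(OCc4ccccc4)c(OCc4ccccc4)c(OCc4ccccc4)c2)[C@H]3c2c(O)c(Br)c3c(c2O)C[C@H](O)[C@@H](c2ccc(O)c(O)c2)O3)c2c(OCc3ccccc3)c(Br)c(OCc3ccccc3)c(Br)c2O[C@@H]1c1ccc(OCc2ccccc2)c(OCc2ccccc2)c1)c1cc(OCc2ccccc2)c(OCc2ccccc2)c(OCc2ccccc2)c1
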